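(All runs are calculated with constants of no real substance; the scatter is artificial.)

The target is a poor count of what has reacted: in the ochre run it drops from 40% at 20.0 h to 27% at 40.0 h, so it is turning into something I cannot read. I count nucleophile instead.

all flasks: solid electrophile 0.75 M

| run | nucleophile | protic impurity | remark | time |
|---|---|---|---|---|
| green | 0.54 M | 0.75 M | run made earlier |  |
| ochre | 1.5 M | 0.75 M | run made earlier |  |
| spring | 0.900 M | 0.750 M |  | 3.0 d |
| autumn | 1.80 M | 0.750 M |  | 3.0 d |

| run | time / h | solid electrophile / % | target / % |
|---|---|---|---|
| green | 8.00 | 58 | 11 |
| green | 15.0 | 39 | 13 |
| green | 20.0 | 36 | 13 |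
| green | 30.0 | 32 | 9 |
| green | 40.0 | 28 | 13 |
| ochre | 8.00 | 48 | 34 |
| ochre | 15.0 | 15 | 37 |
| ochre | 20.0 | 2 | 40 |
| ochre | 30.0 | 0 | 33 |
| ochre | 40.0 | 0 | 27 |

(standard deviation of a reading: 2 percentage points)

- at the start none of the solid electrophile is in solution
- what has only dissolved of solid electrophile counts as not reacted

1. part of the solid electrophile that has reacted (what has only dissolved counts as not reacted) at the end, spring
2. part of the solid electrophile that has reacted (what has only dissolved counts as not reacted) at the end, autumn
3. what raising the concentration of nucleophile from its lowest to its highest value here does to the part of the solid electrophile that has reacted (what has only dissolved counts as not reacted) (changes below 5 percentage points count as none) (no change / it falls / it rises)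

I reckon the nucleophile as shared between the solid electrophile and the protic impurity, whose charges are the same in spring and autumn. Spring carries 0.200 and autumn 1.40 of what I call the surplus: nucleophile charged less impurity charged, per solid electrophile charged. In one extreme the impurity takes its whole charge first, and the part reacted equals the surplus: 20.0% in spring, 100% in autumn. In the other extreme the impurity takes nothing, and spring's 1.20 equivalents cover the charge. So spring lies between those ends, while autumn stands at the top in both.

The earlier runs place them. Green, with a surplus of −0.280, stalls with target near 13% and 28% of the solid standing. Ochre, at 1.00, reads 0% solid by 30.0 h. I put spring in the lower part of its range and autumn near the top.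

The forecast says 32% for spring (range 23% to 43%) and 99% for autumn (93% to 100%), with the trend: it rises. Of green it reads that “the nucleophile is dead, mostly quenched by the protic impurity”.

The simulation gives 39.9% for spring and 84.7% for autumn; the trend is: it rises, by 45 percentage points. The main reason is the difference in concentration of nucleophile: autumn reads 84.7%, and without that difference it reads 39.9%.

    electrophile + nucleophile → acid set free + target (k = 0.0230 /M/min)
    nucleophile + acid set free ⇌ protonated nucleophile, settled at all times (K = 500 /M)
    target ⇌ isomer of the product (K = 2.00, k = 6.30 × 10⁻⁴ /min)
    nucleophile + protic impurity → quenched reagent (k = 0.00610 /M/min)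
    solid electrophile ⇌ electrophile, rate k5*(cs5 - [electrophile]) while solid is left; crystals form when [electrophile] > cs5 (solubility = 0.390 M, k = 0.00240 /min)

Autumn's surplus of 1.40 covers the charge, yet the flask reads 84.7%: the quenching of nucleophile, together with reading at 3.0 d rather than later, holds it there. Without the quenching autumn reads 100%, and left for 30.0 d it reads 97.8%. At the end of autumn 0.244% of the nucleophile is free and 0.436 M sits as protonated nucleophile. A neighbouring flask, autumn with 0.30 M of protic impurity, has a surplus of 2.00 and reaches 99.8% at 3.00 d.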